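Remark on the chemistry: ring atoms are numbered as in isochroman-1-one (C1 carbonyl, O2, C3, C4, C4a, C5–C8, C8a) and the side chain as C1'–C11'. The stereocentre of the target reads as 3R. Compounds 1, 2, 5, 10 and 12 are taken as purchasable; methoxyacetylene 14 is not a stock chemical and is made fresh.

## Analysis of the target

Target 18 is a 3,4-dihydroisocoumarin. A benzene ring (ring A: C4a, C5, C6, C7, C8, C8a) is fused along C4a–C8a to a six-membered lactone (ring B: C1, O2, C3, C4, C4a, C8a). Ring A carries a free hydroxyl at C8, hydrogen-bonded to the C1 carbonyl, and a methyl ether at C6; C5 and C7 bear hydrogen. The only stereocentre is C3 (R), the carbinol carbon of the lactone, which carries an eleven-carbon chain with a ketone at C6'. No second stereocentre exists to relay from, so the configuration has to be bought or set outright, and the ketone is too remote to help or interfere. Sensitive points are the lactone (opened by hydroxide), the phenol, the ketone (to be masked against carbon nucleophiles) and the two ring oxygens, which must end up differently substituted. The difficulty is one of economy rather than complexity: a 1,2,3,5-tetrasubstituted benzene with two differentiated oxygens must be joined to an isolated stereocentre without long protecting-group detours. The plan rests on the fact that the six carbons of ring A fall into three two-carbon units, C8a–C8, C7–C6 and C5–C4a. The first and third are already linked through C1–O2–C3–C4, so an open-chain diyne ester holds ring B in latent form and a third alkyne supplying C6 and C7 completes ring A.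

## Retrosynthetic reasoning

**18 back to 16.** The C8–O bond of 18 is traced to a C8–Si bond in aryl silane 16, through the boron compound 17. Electrophilic oxygenation of a ring that already has the 6-methoxy group would go to C5 or C7, not C8, so a silyl group installed during ring construction marks the position instead. The forward reaction must exchange silicon for boron at the ipso carbon under direction by the lactone carbonyl and then oxidise the carbon–boron bond, without cleaving the methyl ether or opening the lactone.

**16 back to 15.** The side-chain ketone of 16 is masked as the cyclic ketal of 15; no skeletal bond is cut. The ketal is needed earlier for two carbanion steps. It is removed before the boron step because a boron halide would attack it anyway and leave intermediates of uncertain constitution.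

**15 back to 11 and 14.** Three bonds of ring A are cut at once: C4a–C8a, C8–C7 and C6–C5. This leads to diyne ester 11, whose terminal alkyne supplies C5 and C4a and whose silyl ynoate supplies C8a and C8, and to methoxyacetylene 14, which supplies C6 with its oxygen and C7. The cut removes both rings in one operation, leaves C3 as a spectator in the tether, and delivers the two ring oxygens already differentiated. The forward [2+2+2] cycloaddition must first couple the two tethered alkynes (closing ring B) and then take up 14 in one orientation. Two factors are relied on for that: the bulk of the silyl group at the C8 terminus, and the matched polarity of an electron-rich alkynyl ether with an ester-conjugated metallacycle.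

**14 back to 12.** Compound 14 is too volatile and labile to store, so it is traced to chloroacetal 12 by two eliminations through its sodium salt 13.

**11 back to 9 and 10.** The acyl–oxygen bond is cut to give homopropargylic alcohol 9 and silyl propiolic acid 10. Esterification at oxygen cannot disturb the stereocentre, and the silyl group arrives with a purchased acid.

**9 back to 8.** The bond between the propargylic CH2 (the future C4) and the alkyne is cut, leading to terminal epoxide 8. An acetylide opens such an epoxide at CH2 only, so the carbinol carbon is again not a reacting centre.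

**8 back to 7, then to 4 (through 6) and 5.** Epoxide 8 comes from chlorohydrin 7 by ring closure. Chlorohydrin 7 is cut at C1'–C2' into organomagnesium compound 6 (made from bromide 4) and (R)-epichlorohydrin 5. This puts the only stereocentre into a cheap enantiopure three-carbon unit. No bond is made or broken at that carbon, so no asymmetric reaction and no resolution are needed; the other option, racemic epoxidation of a terminal alkene with kinetic resolution, would discard half the chain.

**4 back to 3, then to 1 and 2.** Ketal 4 is the protected form of bromoketone 3, which is cut at C6'–C7' into acid chloride 1 and pentyl Grignard reagent 2. The acylation must stop at the ketone and leave the primary bromide for the later Grignard formation.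

## Alternatives that were turned down

**Alternative 1:** Ring A is opened at C4a–C8a and unfolded into a linear poly-β-carbonyl chain, methyl (9R)-9-{[tert-butyl(dimethyl)silyl]oxy}-3,5,7-trioxo-14-(2-pentyl-1,3-dioxolan-2-yl)tetradecanoate A1.
- Forward key step: mild base forms the carbanion between the ester and the first ketone, which adds to the ketone at C7 of the chain in a six-membered aldol closure. Dehydration and enolisation give methyl 2-[(2R)-2-{[tert-butyl(dimethyl)silyl]oxy}-7-(2-pentyl-1,3-dioxolan-2-yl)heptyl]-4,6-dihydroxybenzoate A2. Silyl removal with lactonisation, methylation of the hydroxyl para to the ester, and ketal hydrolysis would follow.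
- For it: both oxygens arrive on the right carbons by construction, so no regiochemical question arises. On this point it is stronger than the chosen route, which has to win its regiochemistry in the ring-forming step.
- Against it:
  - (a) A1 is a mixture of enol tautomers with several cyclisation modes open (C-acylation onto the ester, O-cyclisation to pyranones), so the wanted aldol is one path among several.
  - (b) The C7 ketone of A1 has the silyloxy-bearing C9 in the β position, so the base that triggers the aldol can expel silanolate by E1cB across C8–C9 and erase the only stereocentre.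
  - (c) A1 must be assembled by acylating a polyanion with a chiral β-silyloxy acid derivative that itself takes several steps.
  - (d) Two phenols must be told apart after the ring is made.
- Comparison: the step count is not lower than in the chosen route. The chosen route never has a base-labile β-oxygenated ketone and carries the 6-methoxy group and the C8 placeholder as different groups from the start.

**Alternative 2:** The C3–C4 unit is taken as a vinyl group and the bonds on both sides, C4a–C4 and C3–C1', are cut; the C3–O bond is traced to C3–B. The components are aryl triflate 7-methoxy-2,2-dimethyl-4-oxo-4H-1,3-benzodioxin-5-yl trifluoromethanesulfonate A3, boronate 2-pentyl-2-[5-(4,4,5,5-tetramethyl-1,3,2-dioxaborolan-2-yl)pentyl]-1,3-dioxolane A4, and vinyllithium.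
- Forward key step: A4 and vinyllithium form a vinylboron ate complex. The arylpalladium species from A3 (Pd(OAc)2, chiral MandyPhos ligand) activates the alkene and triggers a 1,2-shift of the alkyl group from boron to the adjacent carbon while the aryl group bonds to the terminal carbon. The product is 7-methoxy-2,2-dimethyl-5-[(2R)-7-(2-pentyl-1,3-dioxolan-2-yl)-2-(4,4,5,5-tetramethyl-1,3,2-dioxaborolan-2-yl)heptyl]-4H-1,3-benzodioxin-4-one A5. Oxidation of C–B with retention, lactonisation onto the masked salicylate (which frees the C8 hydroxyl) and ketal hydrolysis would finish.
- For it: three components, two C–C bonds and the stereocentre in one catalytic step, on an arene bought with its oxygens in place. In convergence and step count it is stronger than the chosen route.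
- Against it:
  - The triflate of A3 sits next to the ring carbonyl carbon, so the electrophile is hindered and electron-rich.
  - The metallate shift has to outrun direct Suzuki-type vinyl transfer.
  - The enantiomeric purity at C3 depends entirely on ligand control with an unbranched migrating group, and the oily intermediates offer no means of upgrading it.
  - The benzodioxinone carbonyl is exposed to any organolithium not bound as the ate complex.
- Comparison: the chosen route takes C3 from an enantiopure building block and never reacts at that carbon, so enantiopurity is not at stake in any step.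

**Alternative 3:** Only C1 is removed, by cutting C8a–C1 and C1–O2. The precursor is (2R)-1-(3,5-dimethoxyphenyl)-7-(2-pentyl-1,3-dioxolan-2-yl)heptan-2-ol A6.
- Forward key step: the hydroxyl binds divalent palladium (Pd(OAc)2 with an N-protected amino acid ligand) and directs palladation of an ortho C–H bond. Carbon monoxide inserts and C–O reductive elimination gives (3R)-6,8-dimethoxy-3-[5-(2-pentyl-1,3-dioxolan-2-yl)pentyl]isochroman-1-one A7. A stoichiometric oxidant returns zerovalent palladium to the divalent state. Chelation-assisted cleavage of the C8 methyl ether and ketal hydrolysis would finish.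
- For it: A6 is one step from epoxide 8, and the arene is symmetric, so both ortho C–H bonds give the same product. In step economy it is clearly stronger than the chosen route.
- Against it:
  - The C–H bond to be metalated lies between the side chain and a methoxy group, the kind of flanked position that concerted palladation avoids.
  - The directing group is a secondary alcohol with a β-hydrogen, so oxidation to the ketone under divalent palladium and oxidant competes with the wanted pathway.
  - The electron-rich ring invites undirected palladation and oxidative coupling.
  - Two methyl ethers must be differentiated at the end.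
- Comparison: the chosen route forms both rings and places two different oxygen functions in one redox-neutral catalytic operation, with no oxidant near the free carbinol.

Key step: step 8

## Route

Step 1
Reactants: 1 5-bromopentanoyl chloride; 2 pentylmagnesium bromide
Product: 3 1-bromodecan-5-one
Conditions: Fe(acac)3 (3 mol%), THF, −78 °C, 2 added over 15 min
Reagents that add atoms: none
Why: Iron-catalysed acylation of a Grignard reagent by an acid chloride is complete within minutes at −78 °C, faster than addition of 2 to the new ketone or reaction at the primary C–Br bond, so the bromoketone should form without over-addition.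

Step 2
Reactants: 3 1-bromodecan-5-one
Product: 4 2-(4-bromobutyl)-2-pentyl-1,3-dioxolane
Conditions: HOCH2CH2OH, p-TsOH·H2O (cat.), toluene, reflux, Dean–Stark
Reagents that add atoms: ethylene glycol, OCCO
Why: Acid-catalysed ketalisation driven by azeotropic removal of water; the dioxolane shields the future C6' ketone from the organomagnesium and acetylide steps and is inert to base.

Step 3
Reactants: 4 2-(4-bromobutyl)-2-pentyl-1,3-dioxolane; 5 (R)-epichlorohydrin [(2R)-2-(chloromethyl)oxirane]
Product: 7 (2R)-1-chloro-7-(2-pentyl-1,3-dioxolan-2-yl)heptan-2-ol, via alkylmagnesium bromide 6 (not isolated)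
Conditions: Mg, THF, 40 °C; then CuI (10 mol%), 5, THF, −40 → −20 °C; aqueous work-up at pH 7
Reagents that add atoms: none
Why: Copper-catalysed SN2 opening of the terminal epoxide by the primary Grignard reagent 6 occurs at the unsubstituted ring carbon and, at low temperature, faster than displacement of chloride; the stereocentre of 5 is not a reacting centre, so its configuration passes unchanged into 7 (R, with OH > CH2Cl > chain CH2).

Step 4
Reactants: 7 (2R)-1-chloro-7-(2-pentyl-1,3-dioxolan-2-yl)heptan-2-ol
Product: 8 2-{5-[(2R)-oxiran-2-yl]pentyl}-2-pentyl-1,3-dioxolane
Conditions: NaOH (2 M aq), THF, 0 °C → rt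
Reagents that add atoms: none
Why: Intramolecular Williamson etherification (3-exo-tet) of the chlorohydrin; the C–O bond at the stereocentre is not broken, so 8 keeps the R configuration.

Step 5
Reactants: 8 2-{5-[(2R)-oxiran-2-yl]pentyl}-2-pentyl-1,3-dioxolane
Product: 9 (4R)-9-(2-pentyl-1,3-dioxolan-2-yl)non-1-yn-4-ol
Conditions: LiC≡CH·H2NCH2CH2NH2, DMSO, 0 °C → rt
Reagents that add atoms: lithium acetylide–ethylenediamine complex, [Li+].[C-]#C.NCCN
Why: SN2 opening of the monosubstituted epoxide by acetylide at the CH2 carbon in a dipolar aprotic solvent; the carbinol stereocentre is not involved and the ketal is stable to the base.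

Step 6
Reactants: 9 (4R)-9-(2-pentyl-1,3-dioxolan-2-yl)non-1-yn-4-ol; 10 3-(trimethylsilyl)prop-2-ynoic acid
Product: 11 (4R)-9-(2-pentyl-1,3-dioxolan-2-yl)non-1-yn-4-yl 3-(trimethylsilyl)prop-2-ynoate
Conditions: DCC, DMAP (5 mol%), CH2Cl2, −20 → 0 °C
Reagents that add atoms: none
Why: Steglich esterification; acylation takes place at oxygen, so the carbinol carbon keeps its configuration, and low temperature with little DMAP limits conjugate addition to the silyl ynoate and loss of the C-silyl group.

Step 7
Reactants: 12 2-chloro-1,1-dimethoxyethane (chloroacetaldehyde dimethyl acetal)
Product: 14 methoxyacetylene, via sodium methoxyacetylide 13 (not isolated)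
Conditions: NaNH2 (3 equiv), liq. NH3, −33 °C; NH3 evaporated; cold sat. aq NaCl, −20 °C; distilled into a −78 °C trap and taken up in cold ClCH2CH2Cl
Reagents that add atoms: none
Why: Twofold base-induced elimination (HCl and MeOH) from the α-chloroacetal and deprotonation give the sodium acetylide, which is protonated on cold aqueous quench; this is the established way to 1-alkoxyalkynes from haloacetals, and the low-boiling product is collected cold and used at once.

Step 8
Reactants: 11 (4R)-9-(2-pentyl-1,3-dioxolan-2-yl)non-1-yn-4-yl 3-(trimethylsilyl)prop-2-ynoate; 14 methoxyacetylene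
Product: 15 (3R)-6-methoxy-3-[5-(2-pentyl-1,3-dioxolan-2-yl)pentyl]-8-(trimethylsilyl)isochroman-1-one
Conditions: Cp*RuCl(cod) (5–10 mol%), 14 (3 equiv), ClCH2CH2Cl, slow addition of 11 by syringe pump, 0 → 40 °C, closed vessel
Reagents that add atoms: none
Why: Cp*RuCl(cod) loses cyclooctadiene and the divalent ruthenium fragment binds both alkynes of 11; oxidative coupling joins the two tether-bound alkyne carbons (C4a–C8a) to a tetravalent ruthenacyclopentadiene fused to the new lactone, so ring B closes by intramolecular oxidative cyclisation with both triple bonds exo to the forming six-membered ring. Methoxyacetylene 14 then coordinates and inserts into a Ru–C bond, and reductive elimination forms C8–C7 and C6–C5, closing ring A as the third two-carbon unit of a formal [2+2+2] cycloaddition and releasing the catalyst. The closest known reaction type is the ruthenium- or rhodium-catalysed cocyclisation of ester-tethered diynes with terminal monoalkynes to benzo-fused lactones; what is specific to this case is the four-atom ester tether combined with an alkynyl ether partner. No stereocentre is formed; C3 lies in the tether, is not a reacting centre and stays R. The step needs cross-selectivity over self-coupling of 11 or of 14, which slow addition of 11 into an excess of 14 should secure. It also needs one orientation of 14 (oxygen-bearing carbon to C5, CH to C8): the bulky SiMe3 at the C8 terminus keeps the substituted alkyne carbon away from it, and the polarity agrees, since the nucleophilic CH of the alkynyl ether pairs with the ester-conjugated C8 and the donor methoxy group ends para to the acceptor-bearing C8a. Because ring B can only close from the less populated s-cis ester conformer, a warm, dilute, slow-addition protocol is chosen.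

Step 9
Reactants: 15 (3R)-6-methoxy-3-[5-(2-pentyl-1,3-dioxolan-2-yl)pentyl]-8-(trimethylsilyl)isochroman-1-one
Product: 16 (3R)-6-methoxy-3-(6-oxoundecyl)-8-(trimethylsilyl)isochroman-1-one
Conditions: PPTS (cat.), acetone/H2O, 50 °C
Reagents that add atoms: water, O
Why: Acid-catalysed ketal hydrolysis with exchange to acetone; the C8–Si bond is meta to the methoxy group and ortho to the carbonyl, hence poorly activated towards protodesilylation under this mild acid, and the ketal is removed here because the Lewis acid of the next step would attack it in any case.

Step 10
Reactants: 16 (3R)-6-methoxy-3-(6-oxoundecyl)-8-(trimethylsilyl)isochroman-1-one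
Product: 18 (3R)-8-hydroxy-6-methoxy-3-(6-oxoundecyl)isochroman-1-one, via aryldichloroborane 17 (not isolated)
Conditions: BCl3 (3 equiv), CH2Cl2, −78 → 0 °C; volatiles removed; H2O2, aq NaHCO3, THF, 0 °C
Reagents that add atoms: hydrogen peroxide, OO
Why: ipso-Borodesilylation: BCl3 bound to the lactone carbonyl is delivered to the neighbouring C8, the arenium ion is stabilised by the β-silicon, and loss of Me3SiCl leaves the C8–BCl2 compound 17 as a five-membered O→B chelate; hydroperoxide then adds to boron and 1,2-aryl migration gives the phenol. Bicarbonate pH and 0 °C should spare the lactone, and the unchelated 6-methyl ether is not expected to be cleaved by BCl3 at this temperature.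

## Compound list

1 | 5-bromopentanoyl chloride | BrCCCCC(=O)Cl | starting material
2 | pentylmagnesium bromide | CCCCC[Mg]Br | starting material
3 | 1-bromodecan-5-one | CCCCCC(=O)CCCCBr | intermediate
4 | 2-(4-bromobutyl)-2-pentyl-1,3-dioxolane | CCCCCC1(CCCCBr)OCCO1 | intermediate
5 | (R)-epichlorohydrin, (2R)-2-(chloromethyl)oxirane | ClC[C@H]1CO1 | starting material
6 | [4-(2-pentyl-1,3-dioxolan-2-yl)butyl]magnesium bromide | CCCCCC1(CCCC[Mg]Br)OCCO1 | intermediate (not isolated)
7 | (2R)-1-chloro-7-(2-pentyl-1,3-dioxolan-2-yl)heptan-2-ol | ClC[C@H](O)CCCCCC1(CCCCC)OCCO1 | intermediate
8 | 2-{5-[(2R)-oxiran-2-yl]pentyl}-2-pentyl-1,3-dioxolane | CCCCCC1(CCCCC[C@@H]2CO2)OCCO1 | intermediate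
9 | (4R)-9-(2-pentyl-1,3-dioxolan-2-yl)non-1-yn-4-ol | C#CC[C@H](O)CCCCCC1(CCCCC)OCCO1 | intermediate
10 | 3-(trimethylsilyl)prop-2-ynoic acid | C[Si](C)(C)C#CC(=O)O | starting material
11 | (4R)-9-(2-pentyl-1,3-dioxolan-2-yl)non-1-yn-4-yl 3-(trimethylsilyl)prop-2-ynoate | C#CC[C@H](OC(=O)C#C[Si](C)(C)C)CCCCCC1(CCCCC)OCCO1 | intermediate
12 | 2-chloro-1,1-dimethoxyethane | COC(CCl)OC | starting material
13 | sodium methoxyacetylide | COC#[C-].[Na+] | intermediate (not isolated)
14 | methoxyacetylene (methoxyethyne) | COC#C | intermediate
15 | (3R)-6-methoxy-3-[5-(2-pentyl-1,3-dioxolan-2-yl)pentyl]-8-(trimethylsilyl)isochroman-1-one | COc1cc2C[C@@H](CCCCCC3(CCCCC)OCCO3)OC(=O)c2c(c1)[Si](C)(C)C | intermediate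
16 | (3R)-6-methoxy-3-(6-oxoundecyl)-8-(trimethylsilyl)isochroman-1-one | CCCCCC(=O)CCCCC[C@@H]1Cc2cc(OC)cc([Si](C)(C)C)c2C(=O)O1 | intermediate
17 | dichloro[(3R)-6-methoxy-1-oxo-3-(6-oxoundecyl)isochroman-8-yl]borane | CCCCCC(=O)CCCCC[C@@H]1Cc2cc(OC)cc(B(Cl)Cl)c2C(=O)O1 | intermediate (not isolated)
18 | (3R)-8-hydroxy-6-methoxy-3-(6-oxoundecyl)isochroman-1-one | CCCCCC(=O)CCCCC[C@@H]1Cc2cc(OC)cc(O)c2C(=O)O1 | target

## Step count and least certain steps

Total: 10 steps. Longest linear sequence: 9 steps (steps 1–6, 8, 9, 10, from 1); step 7 is a one-step side branch that feeds step 8.

**Step 8 (key step).** Four processes are most likely to go wrong: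
- The catalyst and 14 are consumed by self-oligomerisation of the reactive alkynyl ether.
- Cyclotrimerisation proceeds through the terminal alkyne of 11 alone and leaves the hindered silyl ynoate unreacted.
- Compound 14 inserts in the reversed orientation, because the oxygen substituent is small and its electronic bias in a ruthenacycle is not established.
- Ring B fails to close, since the ester prefers the s-trans geometry and 1,7-diynes form the bicyclic metallacycle less readily than 1,6-diynes.

The fallback gives up the cycloaddition and builds the ring system on a purchased arene. It sets out from epoxide 8 and comes back to the route at target 18. Epoxide 8 is opened at its CH2 terminus by commercial 3,5-dimethoxyphenylmagnesium bromide with catalytic CuI (THF, −30 °C) to give (2R)-1-(3,5-dimethoxyphenyl)-7-(2-pentyl-1,3-dioxolan-2-yl)heptan-2-ol F1 (the same structure as A6). N-Bromosuccinimide (MeCN, NaHCO3, 0 °C) should brominate the ring position between the side chain and a methoxy group, para to the other methoxy group, giving (2R)-1-(2-bromo-3,5-dimethoxyphenyl)-7-(2-pentyl-1,3-dioxolan-2-yl)heptan-2-ol F2. Palladium-catalysed carbonylative lactonisation through the free hydroxyl (Pd(OAc)2, Xantphos, CO 1 atm, Et3N, toluene, 100 °C) closes ring B to (3R)-6,8-dimethoxy-3-[5-(2-pentyl-1,3-dioxolan-2-yl)pentyl]isochroman-1-one F3 (the same structure as A7, here reached through an aryl bromide rather than C–H activation). Ketal hydrolysis (PPTS, acetone/H2O) gives (3R)-6,8-dimethoxy-3-(6-oxoundecyl)isochroman-1-one F4. BCl3 (CH2Cl2, −78 → 0 °C), which cleaves only the methyl ether chelated to the lactone carbonyl, then gives 18.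

**Step 10.** The ipso-substitution may not take place. The ring is deactivated by the complexed lactone, and C8 gets no help from the 6-methoxy group, which is meta to it. Protodesilylation by adventitious HCl or slow cleavage of the 6-methyl ether could then take over. The fallback replaces the silicon-to-boron exchange by a carbonyl-directed C–H oxygenation. It sets out from 16 and comes back at 18. Fluoride-induced protodesilylation (CsF, DMF/H2O, 80 °C; acidic work-up to re-close any opened lactone) gives (3R)-6-methoxy-3-(6-oxoundecyl)isochroman-1-one F5. Ester-directed ortho-hydroxylation ([RuCl2(p-cymene)]2 cat., K2S2O8, CF3CO2H/(CF3CO)2O, 80 °C) should then oxygenate C8, the only C–H bond within reach of the lactone carbonyl. The primary product is (3R)-6-methoxy-1-oxo-3-(6-oxoundecyl)isochroman-8-yl trifluoroacetate F6, which is hydrolysed on aqueous work-up to 18.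

**Step 7.** The chemistry is established; the danger is loss of the low-boiling product and its polymerisation during isolation, together with hazardous dry acetylide residues. The fallback isolates the alkyne as a distillable, storable C-silyl derivative. It sets out from sodium methoxyacetylide 13 and comes back at 14. After evaporation of ammonia, the salt is suspended in Et2O and silylated with Me3SiCl at −20 °C to give (methoxyethynyl)trimethylsilane F7, which is distilled and kept cold. Shortly before step 8 it is desilylated with catalytic K2CO3 in MeOH, and the liberated 14 is swept with argon into cold ClCH2CH2Cl.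

**Step 1.** Over-addition of 2 to the ketone, or iron-mediated reaction at the primary C–Br bond, may erode the bromoketone if addition or temperature control is imperfect. The fallback replaces kinetic control by a chelate-stabilised intermediate. It sets out from 1 and comes back at 3. Acid chloride 1 is treated with N,O-dimethylhydroxylamine hydrochloride and pyridine (CH2Cl2, 0 °C) to give the Weinreb amide 5-bromo-N-methoxy-N-methylpentanamide F8. Addition of 2 (THF, −20 °C) then stops at the tetrahedral magnesium chelate and gives 3 on aqueous work-up.

## Further compounds

F1 | step 8 | (2R)-1-(3,5-dimethoxyphenyl)-7-(2-pentyl-1,3-dioxolan-2-yl)heptan-2-ol | COc1cc(OC)cc(C[C@H](O)CCCCCC2(CCCCC)OCCO2)c1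
F2 | step 8 | (2R)-1-(2-bromo-3,5-dimethoxyphenyl)-7-(2-pentyl-1,3-dioxolan-2-yl)heptan-2-ol | COc1cc(OC)c(Br)c(C[C@H](O)CCCCCC2(CCCCC)OCCO2)c1
F3 | step 8 | (3R)-6,8-dimethoxy-3-[5-(2-pentyl-1,3-dioxolan-2-yl)pentyl]isochroman-1-one | COc1cc2C[C@@H](CCCCCC3(CCCCC)OCCO3)OC(=O)c2c(OC)c1
F4 | step 8 | (3R)-6,8-dimethoxy-3-(6-oxoundecyl)isochroman-1-one | CCCCCC(=O)CCCCC[C@@H]1Cc2cc(OC)cc(OC)c2C(=O)O1
F5 | step 10 | (3R)-6-methoxy-3-(6-oxoundecyl)isochroman-1-one | CCCCCC(=O)CCCCC[C@@H]1Cc2cc(OC)ccc2C(=O)O1
F6 | step 10 | (3R)-6-methoxy-1-oxo-3-(6-oxoundecyl)isochroman-8-yl trifluoroacetate | CCCCCC(=O)CCCCC[C@@H]1Cc2cc(OC)cc(OC(=O)C(F)(F)F)c2C(=O)O1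
F7 | step 7 | (methoxyethynyl)trimethylsilane | COC#C[Si](C)(C)C
F8 | step 1 | 5-bromo-N-methoxy-N-methylpentanamide | CON(C)C(=O)CCCCBr
A1 | alternative 1 | methyl (9R)-9-{[tert-butyl(dimethyl)silyl]oxy}-3,5,7-trioxo-14-(2-pentyl-1,3-dioxolan-2-yl)tetradecanoate | COC(=O)CC(=O)CC(=O)CC(=O)C[C@H](O[Si](C)(C)C(C)(C)C)CCCCCC1(CCCCC)OCCO1
A2 | alternative 1 | methyl 2-[(2R)-2-{[tert-butyl(dimethyl)silyl]oxy}-7-(2-pentyl-1,3-dioxolan-2-yl)heptyl]-4,6-dihydroxybenzoate | COC(=O)c1c(O)cc(O)cc1C[C@H](O[Si](C)(C)C(C)(C)C)CCCCCC2(CCCCC)OCCO2
A3 | alternative 2 | 7-methoxy-2,2-dimethyl-4-oxo-4H-1,3-benzodioxin-5-yl trifluoromethanesulfonate | COc1cc(OS(=O)(=O)C(F)(F)F)c2C(=O)OC(C)(C)Oc2c1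
A4 | alternative 2 | 2-pentyl-2-[5-(4,4,5,5-tetramethyl-1,3,2-dioxaborolan-2-yl)pentyl]-1,3-dioxolane | CCCCCC1(CCCCCB2OC(C)(C)C(C)(C)O2)OCCO1
A5 | alternative 2 | 7-methoxy-2,2-dimethyl-5-[(2R)-7-(2-pentyl-1,3-dioxolan-2-yl)-2-(4,4,5,5-tetramethyl-1,3,2-dioxaborolan-2-yl)heptyl]-4H-1,3-benzodioxin-4-one | COc1cc(C[C@H](B3OC(C)(C)C(C)(C)O3)CCCCCC4(CCCCC)OCCO4)c2C(=O)OC(C)(C)Oc2c1
A6 | alternative 3 | (2R)-1-(3,5-dimethoxyphenyl)-7-(2-pentyl-1,3-dioxolan-2-yl)heptan-2-ol | COc1cc(OC)cc(C[C@H](O)CCCCCC2(CCCCC)OCCO2)c1
A7 | alternative 3 | (3R)-6,8-dimethoxy-3-[5-(2-pentyl-1,3-dioxolan-2-yl)pentyl]isochroman-1-one | COc1cc2C[C@@H](CCCCCC3(CCCCC)OCCO3)OC(=O)c2c(OC)c1
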